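**Plan**

- Retrosynthesis (chain numbered from the benzylic carbon C1'): the two O-protecting groups come off first. Then the aryl–C1' and C4'–C5' bonds are cut together, leaving an arylzinc reagent, isoprene and a C5'–C16' enal. The enal is cut at C14'=C15' (metathesis), at C12'–C13' (allylation) and at the C12' oxygen, back to geranyl acetate.
- What permits the central cut: C1'–C2'=C3'(CH3)–C4' is an unbroken isoprene unit held between an arene carbon and the carbinol carbon C5', and C5'–C12' is a geranyl skeleton oxidised at both ends. The benzene ring is the only ring and is bought with the phenol, so no ring is formed anywhere.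
- Forward: geranyl acetate is oxidised at C12', allylated, extended to the prenyl terminus, silylated and taken to the C5' aldehyde. The bromophenol-derived aryl(alkyl)zinc, whose (trimethylsilyl)methyl group is a non-transferable spectator ligand so that every aryl group made can be delivered, is prepared separately. Nickel joins arene, isoprene and enal, and two deprotections finish.
- Stereochemistry: 12'R comes from a reagent-controlled Brown allylboration and 5'R from the chiral ligand on nickel. The 6'E and 10'E alkenes come from geranyl acetate and E-selective SeO2 oxidation, and 2'E from the syn-allylnickel intermediate.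

Key step: step 10

Assumption: which antipode of the nickel ligand induces 5'R cannot be told in advance, so both antipodes are tried once and the one giving the 5'R carbinol is used in step 10.

**Route**

Step 1
Reactants: 1 geranyl acetate
Product: 3 (2E,6E)-3,7-dimethyl-8-oxoocta-2,6-dien-1-yl acetate, via 8-hydroxygeranyl acetate 2 (not isolated)
Conditions: SeO2 (catalytic), t-BuOOH, salicylic acid (catalytic), CH2Cl2, rt; crude mixture, MnO2, CH2Cl2, rt
Reagents that add atoms: selenium dioxide, O=[Se]=O (delivers the new oxygen); tert-butyl hydroperoxide, CC(C)(C)OO (terminal oxidant that restores SeO2)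
Why: Riley allylic oxidation (ene reaction, then [2,3]-sigmatropic shift) attacks the E-methyl group of the electron-rich distal trisubstituted alkene, the proximal alkene being deactivated by the allylic acetate, and MnO2 oxidation of the allylic alcohol then converges the alcohol/aldehyde mixture on the E-enal.

Step 2
Reactants: 3 (2E,6E)-3,7-dimethyl-8-oxoocta-2,6-dien-1-yl acetate
Product: 5 (2E,6E,8R)-8-hydroxy-3,7-dimethylundeca-2,6,10-trien-1-yl acetate, via borinate ester 4 (not isolated)
Conditions: (lIpc)2B(allyl) of the (−)-α-pinene series (commercial 1 M solution in pentane), Et2O, −78 °C; then 30% H2O2, aqueous NaHCO3, 0 °C to rt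
Reagents that add atoms: B-allyldiisopinocampheylborane derived from (−)-α-pinene, C=CCB([C@H]1C[C@H]2C[C@@H]([C@@H]1C)C2(C)C)[C@H]1C[C@H]2C[C@@H]([C@@H]1C)C2(C)C
Why: Brown allylboration through a closed chair transition state in which the isopinocampheyl groups of the (−)-α-pinene series send the allyl group to the Re face of the aldehyde, which sets 8R (the later C12'), while the acetate survives the low temperature and the bicarbonate-buffered peroxide work-up.

Step 3
Reactants: 5 (2E,6E,8R)-8-hydroxy-3,7-dimethylundeca-2,6,10-trien-1-yl acetate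
Product: 6 (2E,6E,8R)-8-hydroxy-3,7,11-trimethyldodeca-2,6,10-trien-1-yl acetate
Conditions: 2-methyl-2-butene (large excess), second-generation Grubbs catalyst (H2IMes)(PCy3)Cl2Ru=CHPh (5 mol %), CH2Cl2, rt to 40 °C
Reagents that add atoms: 2-methyl-2-butene, CC=C(C)C
Why: Olefin cross-metathesis in which only the monosubstituted terminal alkene engages the ruthenium carbene and takes up the isopropylidene unit with loss of propene, the two trisubstituted alkenes being too hindered to react under these mild conditions.

Step 4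
Reactants: 6 (2E,6E,8R)-8-hydroxy-3,7,11-trimethyldodeca-2,6,10-trien-1-yl acetate
Product: 7 (2E,6E,8R)-8-(tert-butyldimethylsilyloxy)-3,7,11-trimethyldodeca-2,6,10-trien-1-yl acetate
Conditions: TBSCl, imidazole, DMF, rt
Reagents that add atoms: tert-butyldimethylsilyl chloride, CC(C)(C)[Si](C)(C)Cl
Why: Imidazole-promoted O-silylation of the only free hydroxyl masks C12' against the later oxidation and the organozinc reagent, and no other group reacts.

Step 5
Reactants: 7 (2E,6E,8R)-8-(tert-butyldimethylsilyloxy)-3,7,11-trimethyldodeca-2,6,10-trien-1-yl acetate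
Product: 8 (2E,6E,8R)-8-(tert-butyldimethylsilyloxy)-3,7,11-trimethyldodeca-2,6,10-trien-1-ol
Conditions: K2CO3, MeOH, rt
Reagents that add atoms: none
Why: Base-catalysed transesterification removes the primary acetate as methyl acetate, and the secondary silyl ether is stable to methanolic carbonate.

Step 6
Reactants: 8 (2E,6E,8R)-8-(tert-butyldimethylsilyloxy)-3,7,11-trimethyldodeca-2,6,10-trien-1-ol
Product: 9 (2E,6E,8R)-8-(tert-butyldimethylsilyloxy)-3,7,11-trimethyldodeca-2,6,10-trienal
Conditions: MnO2, CH2Cl2, rt
Reagents that add atoms: none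
Why: MnO2 oxidation of a primary allylic alcohol stops at the enal and keeps the E geometry of the C6'=C7' bond, the only other carbinol being silylated.

Step 7
Reactants: 10 4-methoxy-2-methylphenol
Product: 11 2-bromo-4-methoxy-6-methylphenol
Conditions: NBS, i-Pr2NH (catalytic), CH2Cl2, 0 °C
Reagents that add atoms: N-bromosuccinimide, O=C1CCC(=O)N1Br
Why: Amine-mediated electrophilic aromatic bromination is directed by the free hydroxyl to its only open ortho position, the para position being blocked by the methoxy group.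

Step 8
Reactants: 11 2-bromo-4-methoxy-6-methylphenol
Product: 12 1-bromo-5-methoxy-2-(methoxymethoxy)-3-methylbenzene
Conditions: MOMCl, i-Pr2NEt, CH2Cl2, 0 °C to rt
Reagents that add atoms: chloromethyl methyl ether, COCCl
Why: O-Alkylation of the phenol with the reactive chloromethyl ether gives an acetal that carries no acidic hydrogen and tolerates aryllithium and arylzinc species.

Step 9
Reactants: 12 1-bromo-5-methoxy-2-(methoxymethoxy)-3-methylbenzene
Product: 15 [5-methoxy-2-(methoxymethoxy)-3-methylphenyl][(trimethylsilyl)methyl]zinc, via aryllithium 13 (not isolated), via arylzinc chloride 14 (not isolated)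
Conditions: t-BuLi (2 equiv), THF, −78 °C; ZnCl2 (1.0 equiv), −78 to 0 °C; Me3SiCH2Li (1.0 equiv, pentane solution), −78 °C to rt; used as a titrated THF solution
Reagents that add atoms: zinc dichloride, Cl[Zn]Cl; (trimethylsilyl)methyllithium, [Li]C[Si](C)(C)C
Why: Bromine–lithium exchange, helped by chelation from the ortho acetal oxygen, followed by transmetalation to zinc gives arylzinc chloride 14, which (trimethylsilyl)methyllithium caps with a non-transferable alkyl ligand to give a mixed diorganozinc carrying one deliverable aryl group per zinc, while the second equivalent of t-BuLi destroys the tert-butyl bromide so that no alkyl halide reaches the nickel catalyst.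

Step 10
Reactants: 9 (2E,6E,8R)-8-(tert-butyldimethylsilyloxy)-3,7,11-trimethyldodeca-2,6,10-trienal; 15 [5-methoxy-2-(methoxymethoxy)-3-methylphenyl][(trimethylsilyl)methyl]zinc; 16 isoprene
Product: 18 (2E,5R,6E,10E,12R)-12-(tert-butyldimethylsilyloxy)-1-[5-methoxy-2-(methoxymethoxy)-3-methylphenyl]-3,7,11,15-tetramethylhexadeca-2,6,10,14-tetraen-5-ol, via zinc alkoxide 17 (not isolated)
Conditions: Ni(cod)2 (10 mol %), chiral spirobiindane phosphoramidite (12 mol %), 16 (5 equiv), 15 (1.5 equiv), THF–toluene, 0 °C to rt, 9 added slowly; aqueous NH4Cl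
Reagents that add atoms: none
Why: Proposed new method: zerovalent nickel carrying one chiral phosphoramidite binds isoprene and the zinc-activated aldehyde 9 and couples them oxidatively at the CH2 terminus of the methyl-bearing double bond (the C4'–C5' bond), giving a divalent allyl(alkoxy)nickel species, a transient oxanickelacycle whose allyl unit spans C3'–C2'–C1' with C4' syn; 15 then takes the alkoxide onto zinc and hands its aryl group to nickel, and reductive elimination at the unsubstituted terminus C1' forms the aryl–C1' bond, releases the E C2'=C3' alkene as zinc alkoxide 17 and returns zerovalent nickel. The closest known reaction types are the racemic Ni(acac)2-catalysed 1,4-coupling of diorganozincs, 1,3-dienes and aldehydes, which shows this regiochemistry and E geometry with isoprene, and the nickel–phosphoramidite enantioselective reductive coupling of 1,3-dienes with aldehydes under diethylzinc; here the sp2 aryl group should migrate from zinc far faster than the (trimethylsilyl)methyl ligand, and since neither group has a β-hydrogen the transfer must end in carbon–carbon bond formation instead of reduction. No ring is closed in the product, the only cycle being the metallacycle that transmetalation opens again. The new stereocentre C5' is fixed in the oxidative cyclisation by the ligand, which shields one face of the nickel-bound aldehyde, while C12' lies seven bonds away and is a spectator. The step needs regiocontrol on isoprene and E geometry, both secured by the methyl group and the syn-allylnickel arrangement; it needs 1,2- over 1,4-reactivity of the enal, secured by the fully substituted β-carbon C7'; and it needs suppression of direct aryl addition, secured by the low uncatalysed reactivity of diorganozincs towards aldehydes and by the slow addition of 9.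

Step 11
Reactants: 18 (2E,5R,6E,10E,12R)-12-(tert-butyldimethylsilyloxy)-1-[5-methoxy-2-(methoxymethoxy)-3-methylphenyl]-3,7,11,15-tetramethylhexadeca-2,6,10,14-tetraen-5-ol
Product: 20 2-[(2E,5R,6E,10E,12R)-12-(tert-butyldimethylsilyloxy)-5-hydroxy-3,7,11,15-tetramethylhexadeca-2,6,10,14-tetraen-1-yl]-4-methoxy-6-methylphenol, via bis(trimethylsilyl) ether 19 (not isolated)
Conditions: TMSOTf (3 equiv), 2,2'-bipyridyl (4.5 equiv), CH2Cl2, 0 °C to rt; then H2O, rt
Reagents that add atoms: none
Why: Aryl methoxymethyl ether cleavage by TMSOTf/2,2'-bipyridyl converts ArOCH2OMe into the aryl trimethylsilyl ether and an N-(methoxymethyl)bipyridinium salt without free protic acid, so the ortho-allyl phenol cannot cyclise to a chroman and the allylic ethers do not ionise, while the C5' hydroxyl is silylated in passing, both trimethylsilyl ethers are hydrolysed by the added water and the tert-butyldimethylsilyl ether is untouched.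

Step 12
Reactants: 20 2-[(2E,5R,6E,10E,12R)-12-(tert-butyldimethylsilyloxy)-5-hydroxy-3,7,11,15-tetramethylhexadeca-2,6,10,14-tetraen-1-yl]-4-methoxy-6-methylphenol
Product: 21 2-[(2E,5R,6E,10E,12R)-5,12-dihydroxy-3,7,11,15-tetramethylhexadeca-2,6,10,14-tetraen-1-yl]-4-methoxy-6-methylphenol
Conditions: TBAF, THF, 0 °C to rt
Reagents that add atoms: none
Why: Fluoride desilylation, driven by the strength of the Si–F bond, frees the C12' hydroxyl under non-acidic conditions that leave both stereocentres and all four alkenes unchanged, and it would also clear any trimethylsilyl ether left from step 11.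

**Compound list**

1 | geranyl acetate | CC(=O)OC/C=C(\C)CCC=C(C)C | starting material
2 | (2E,6E)-8-hydroxy-3,7-dimethylocta-2,6-dien-1-yl acetate (8-hydroxygeranyl acetate) | CC(=O)OC/C=C(\C)CC/C=C(\C)CO | intermediate
3 | (2E,6E)-3,7-dimethyl-8-oxoocta-2,6-dien-1-yl acetate | CC(=O)OC/C=C(\C)CC/C=C(\C)C=O | intermediate
4 | diisopinocampheylborinate ester of 5 | CC(=O)OC/C=C(\C)CC/C=C(\C)[C@H](OB([C@H]1C[C@H]2C[C@@H]([C@@H]1C)C2(C)C)[C@H]1C[C@H]2C[C@@H]([C@@H]1C)C2(C)C)CC=C | intermediate
5 | (2E,6E,8R)-8-hydroxy-3,7-dimethylundeca-2,6,10-trien-1-yl acetate | CC(=O)OC/C=C(\C)CC/C=C(\C)[C@H](O)CC=C | intermediate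
6 | (2E,6E,8R)-8-hydroxy-3,7,11-trimethyldodeca-2,6,10-trien-1-yl acetate | CC(=O)OC/C=C(\C)CC/C=C(\C)[C@H](O)CC=C(C)C | intermediate
7 | (2E,6E,8R)-8-(tert-butyldimethylsilyloxy)-3,7,11-trimethyldodeca-2,6,10-trien-1-yl acetate | CC(=O)OC/C=C(\C)CC/C=C(\C)[C@H](O[Si](C)(C)C(C)(C)C)CC=C(C)C | intermediate
8 | (2E,6E,8R)-8-(tert-butyldimethylsilyloxy)-3,7,11-trimethyldodeca-2,6,10-trien-1-ol | OC/C=C(\C)CC/C=C(\C)[C@H](O[Si](C)(C)C(C)(C)C)CC=C(C)C | intermediate
9 | (2E,6E,8R)-8-(tert-butyldimethylsilyloxy)-3,7,11-trimethyldodeca-2,6,10-trienal | O=C/C=C(\C)CC/C=C(\C)[C@H](O[Si](C)(C)C(C)(C)C)CC=C(C)C | intermediate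
10 | 4-methoxy-2-methylphenol | COc1ccc(O)c(C)c1 | starting material
11 | 2-bromo-4-methoxy-6-methylphenol | COc1cc(C)c(O)c(Br)c1 | intermediate
12 | 1-bromo-5-methoxy-2-(methoxymethoxy)-3-methylbenzene | COCOc1c(C)cc(OC)cc1Br | intermediate
13 | [5-methoxy-2-(methoxymethoxy)-3-methylphenyl]lithium | [Li]c1cc(OC)cc(C)c1OCOC | intermediate
14 | chloro[5-methoxy-2-(methoxymethoxy)-3-methylphenyl]zinc | Cl[Zn]c1cc(OC)cc(C)c1OCOC | intermediate
15 | [5-methoxy-2-(methoxymethoxy)-3-methylphenyl][(trimethylsilyl)methyl]zinc | COc1cc(C)c(OCOC)c([Zn]C[Si](C)(C)C)c1 | intermediate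
16 | isoprene | C=CC(C)=C | starting material
17 | [(trimethylsilyl)methyl]zinc alkoxide of 18 (O–Zn–CH2SiMe3 at C5') | COc1cc(C)c(OCOC)c(C/C=C(\C)C[C@@H](O[Zn]C[Si](C)(C)C)/C=C(\C)CC/C=C(\C)[C@H](O[Si](C)(C)C(C)(C)C)CC=C(C)C)c1 | intermediate
18 | (2E,5R,6E,10E,12R)-12-(tert-butyldimethylsilyloxy)-1-[5-methoxy-2-(methoxymethoxy)-3-methylphenyl]-3,7,11,15-tetramethylhexadeca-2,6,10,14-tetraen-5-ol | COc1cc(C)c(OCOC)c(C/C=C(\C)C[C@@H](O)/C=C(\C)CC/C=C(\C)[C@H](O[Si](C)(C)C(C)(C)C)CC=C(C)C)c1 | intermediate
19 | aryl and C5' bis(trimethylsilyl) ether of 20 (C12' tert-butyldimethylsilyl ether kept) | COc1cc(C)c(O[Si](C)(C)C)c(C/C=C(\C)C[C@@H](O[Si](C)(C)C)/C=C(\C)CC/C=C(\C)[C@H](O[Si](C)(C)C(C)(C)C)CC=C(C)C)c1 | intermediate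
20 | 2-[(2E,5R,6E,10E,12R)-12-(tert-butyldimethylsilyloxy)-5-hydroxy-3,7,11,15-tetramethylhexadeca-2,6,10,14-tetraen-1-yl]-4-methoxy-6-methylphenol | COc1cc(C)c(O)c(C/C=C(\C)C[C@@H](O)/C=C(\C)CC/C=C(\C)[C@H](O[Si](C)(C)C(C)(C)C)CC=C(C)C)c1 | intermediate
21 | 2-[(2E,5R,6E,10E,12R)-5,12-dihydroxy-3,7,11,15-tetramethylhexadeca-2,6,10,14-tetraen-1-yl]-4-methoxy-6-methylphenol | COc1cc(C)c(O)c(C/C=C(\C)C[C@@H](O)/C=C(\C)CC/C=C(\C)[C@H](O)CC=C(C)C)c1 | target

**Count**

Total steps: 12. Longest linear sequence: 9 steps (steps 1 to 6, then 10, 11 and 12, from geranyl acetate).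

**Steps most likely to fail**

Step 10 (new method). The ligand may give poor facial selectivity at C5' in the oxidative cyclisation, or aryl transfer may leak into conjugate or direct addition to the enal. The fallback rests on known reaction types, sets out from 9, 15 and 16 and comes back at 18. The three components would be coupled under the established achiral protocol for diorganozincs, 1,3-dienes and aldehydes (Ni(acac)2 catalytic, THF, rt), which should give the [(trimethylsilyl)methyl]zinc alkoxide of the epimeric carbinols F1 and, after aqueous NH4Cl, (2E,6E,10E,12R)-12-(tert-butyldimethylsilyloxy)-1-[5-methoxy-2-(methoxymethoxy)-3-methylphenyl]-3,7,11,15-tetramethylhexadeca-2,6,10,14-tetraen-5-ol F2 as both C5' epimers. MnO2 in CH2Cl2 would oxidise this allylic carbinol to the corresponding hexadeca-2,6,10,14-tetraen-5-one F3, handled cold and without base so that the C2'=C3' alkene does not move into conjugation. Corey–Bakshi–Shibata reduction with (S)-2-methyl-CBS-oxazaborolidine and catecholborane in toluene at −78 °C, the alkenyl group acting as the large substituent, should deliver the 5'R catechol borate ester F4, whose hydrolysis on work-up returns 18.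

Step 11. The silyl triflate may ionise an allylic C–O bond or trigger cyclisation of the ortho-allyl aryl ether onto the C2'=C3' alkene, or the acetal cleavage may stall. The fallback changes the phenol protecting group, sets out from 11 and comes back at 21. SEMCl and i-Pr2NEt in CH2Cl2 would give {2-[(2-bromo-4-methoxy-6-methylphenoxy)methoxy]ethyl}trimethylsilane F5. t-BuLi in THF at −78 °C would give the aryllithium F6, ZnCl2 the arylzinc chloride F7 and Me3SiCH2Li the mixed aryl[(trimethylsilyl)methyl]zinc F8. Coupling with 9 and 16 as in step 10 would pass through the zinc alkoxide F9 to the 2-(trimethylsilyl)ethoxymethyl analogue of 18 F10. TBAF in DMPU at 80 °C would then remove the silyl ether and the fluoride-labile acetal in one operation and give 21 without any Lewis acid.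

Step 1. The allylic oxidation may stop short, attack other allylic positions or over-oxidise. The fallback builds the enal by olefination, sets out from 1 and comes back at 3. mCPBA in CH2Cl2 at 0 °C would epoxidise the electron-rich distal alkene to (2E)-6,7-epoxy-3,7-dimethyloct-2-en-1-yl acetate F11. H5IO6 in THF–Et2O would cleave the epoxide to (2E)-3-methyl-6-oxohex-2-en-1-yl acetate F12 and acetone. An E-selective Wittig reaction with the stabilised ylide 2-(triphenylphosphoranylidene)propanal in toluene at 90 °C would give 3.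

**Further compounds**

F1 | step 10 | [(trimethylsilyl)methyl]zinc alkoxide of F2, both C5' epimers | COc1cc(C)c(OCOC)c(C/C=C(\C)CC(O[Zn]C[Si](C)(C)C)/C=C(\C)CC/C=C(\C)[C@H](O[Si](C)(C)C(C)(C)C)CC=C(C)C)c1
F2 | step 10 | (2E,6E,10E,12R)-12-(tert-butyldimethylsilyloxy)-1-[5-methoxy-2-(methoxymethoxy)-3-methylphenyl]-3,7,11,15-tetramethylhexadeca-2,6,10,14-tetraen-5-ol, both C5' epimers | COc1cc(C)c(OCOC)c(C/C=C(\C)CC(O)/C=C(\C)CC/C=C(\C)[C@H](O[Si](C)(C)C(C)(C)C)CC=C(C)C)c1
F3 | step 10 | (2E,6E,10E,12R)-12-(tert-butyldimethylsilyloxy)-1-[5-methoxy-2-(methoxymethoxy)-3-methylphenyl]-3,7,11,15-tetramethylhexadeca-2,6,10,14-tetraen-5-one | COc1cc(C)c(OCOC)c(C/C=C(\C)CC(=O)/C=C(\C)CC/C=C(\C)[C@H](O[Si](C)(C)C(C)(C)C)CC=C(C)C)c1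
F4 | step 10 | catechol borate ester of 18 (5'R) | COc1cc(C)c(OCOC)c(C/C=C(\C)C[C@@H](OB2Oc3ccccc3O2)/C=C(\C)CC/C=C(\C)[C@H](O[Si](C)(C)C(C)(C)C)CC=C(C)C)c1
F5 | step 11 | {2-[(2-bromo-4-methoxy-6-methylphenoxy)methoxy]ethyl}trimethylsilane | COc1cc(C)c(OCOCC[Si](C)(C)C)c(Br)c1
F6 | step 11 | (5-methoxy-3-methyl-2-{[2-(trimethylsilyl)ethoxy]methoxy}phenyl)lithium | [Li]c1cc(OC)cc(C)c1OCOCC[Si](C)(C)C
F7 | step 11 | chloro(5-methoxy-3-methyl-2-{[2-(trimethylsilyl)ethoxy]methoxy}phenyl)zinc | Cl[Zn]c1cc(OC)cc(C)c1OCOCC[Si](C)(C)C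
F8 | step 11 | (5-methoxy-3-methyl-2-{[2-(trimethylsilyl)ethoxy]methoxy}phenyl)[(trimethylsilyl)methyl]zinc | COc1cc(C)c(OCOCC[Si](C)(C)C)c([Zn]C[Si](C)(C)C)c1
F9 | step 11 | [(trimethylsilyl)methyl]zinc alkoxide of F10 | COc1cc(C)c(OCOCC[Si](C)(C)C)c(C/C=C(\C)C[C@@H](O[Zn]C[Si](C)(C)C)/C=C(\C)CC/C=C(\C)[C@H](O[Si](C)(C)C(C)(C)C)CC=C(C)C)c1
F10 | step 11 | (2E,5R,6E,10E,12R)-12-(tert-butyldimethylsilyloxy)-1-(5-methoxy-3-methyl-2-{[2-(trimethylsilyl)ethoxy]methoxy}phenyl)-3,7,11,15-tetramethylhexadeca-2,6,10,14-tetraen-5-ol | COc1cc(C)c(OCOCC[Si](C)(C)C)c(C/C=C(\C)C[C@@H](O)/C=C(\C)CC/C=C(\C)[C@H](O[Si](C)(C)C(C)(C)C)CC=C(C)C)c1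
F11 | step 1 | (2E)-6,7-epoxy-3,7-dimethyloct-2-en-1-yl acetate (racemic epoxide) | CC(=O)OC/C=C(\C)CCC1OC1(C)C
F12 | step 1 | (2E)-3-methyl-6-oxohex-2-en-1-yl acetate | CC(=O)OC/C=C(\C)CCC=O
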